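## Analysis of the target

The target 18 is a cyclohexene with ring carbons C1–C6, one ring double bond (C2=C3) and an exocyclic methylene C7 on C3. The numbering used throughout is: C1 = CH–OMe, C2 = ring CH=, C3 = alkene carbon bearing C7H2–OBz, C4 = allylic CH–OH, C5 = CH–OBz, C6 = CH–OH next to C1. The four contiguous stereocentres C4, C5, C6 and C1 all carry oxygen and each is trans to its neighbours (4S,5R,6R,1S in this numbering), so one half-chair can hold all four substituents equatorial or pseudo-equatorial. The oxygen functions are of three kinds in fixed positions: a methyl ether at C1, benzoates at C5 and C7, free hydroxyls at C4 and C6. The C5 benzoate sits between the two free hydroxyls, so acyl migration under base is a standing danger; the allylic C1 ether and C7 benzoate can ionise under acid, and the ring can aromatise by loss of two oxygen groups. The difficulty is therefore the all-trans array of four oxygenated centres with the right O-substituent on each, rather than the carbon skeleton. The strategy rests on the fact that C1 is gamma to C7 through C2=C3. With C7 as an ester, the C1 hydrogens are vinylogously acidic, and a dienolate that is nucleophilic at C1 can close the C1–C6 bond onto a C6 aldehyde, which creates the free C6 hydroxyl beside the C1 methyl ether.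

## Retrosynthetic reasoning

18 ⇒ 17. The two Si–O bonds at C4 and C6 are cut last. Free hydroxyls then flank the C5 benzoate only in the final, non-basic step, which keeps acyl migration out of the route.

17 ⇒ 15 + 16 ⇒ 14 ⇒ 13 ⇒ 12. The two ester C–O bonds at C5 and C7 are cut together, so one acylation of diol 15 with two equivalents of 16 installs both benzoates. C7 of 15 is traced back to the ester of 14, because the key step needs C7 at the ester level. The C5 hydroxyl of 14 is traced back to the aryl ether of 13, a group orthogonal to silyl ethers, so that C5 alone is free when the benzoates go on. The C6 silyl ether of 13 comes from the free hydroxyl of 12.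

12 ⇒ 10 (through 11). The C1–C6 ring bond is cut. It is cut here because C1 is the vinylogous alpha position of the C7 ester and C6 becomes an aldehyde, so the cut removes the ring and two stereocentres (C1, C6) at once. What remains is an open chain with only C4 and C5 as stereocentres. The forward reaction has to form dienolate 11 in the presence of an enolisable aldehyde, react through C1, and set C6–OH trans to C5–O and C1–OMe trans to C6–OH.

10 ⇒ 9. The C6 aldehyde is traced back to a terminal vinyl group by a C=C cleavage. The vinyl group is inert to the preceding steps and allows C5 and C6 to arrive together as an allyl unit.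

9 ⇒ 8 ⇒ 7 ⇒ 6. After removal of the C4 silyl group, the C3–C7 bond is cut: the ester carbon is put on the alkyne carbon next to the C4 carbinol by directed hydrostannation and carbonylation. This is preferred to carrying an acrylate aldehyde, which would be unstable, and the alkene geometry that results is irrelevant because it is lost in 11.

6 ⇒ 3 + 4 (through 5). The C4–C5 bond is cut. One reagent-controlled alkoxyallylboration sets both stereocentres: the Z-geometry of 5 gives the syn (later trans-on-ring) relationship and the terpene ligands give the absolute configuration. C5 arrives already protected and differentiated from C4–OH, and C6 arrives as the vinyl group.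

3 ⇒ 1 (through 2). The formyl C–C bond is cut; 3 is the formylated acetylide of commercial 1, and 4 and 16 are commercial.

## Alternatives that were turned down

Alternative 1: No ring C–C bond is cut; the six ring carbons and C7 are those of ethyl benzoate A1, and the C4–O and C5–O bonds are traced back to the arene. In the forward key step, whole cells expressing toluene dioxygenase cis-dihydroxylate A1 at its 2,3-bond and give the diene diol A2 as one enantiomer.
- For: one step gives an enantiopure ring with C7 at the carboxyl level, C5 in the correct configuration and a free C1=C6 alkene for further oxygenation. On ring construction and enantiopurity this is stronger than the chosen route, which needs seven steps to reach the ring.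
- Against: A2 is a cis-diol, so C4 (allylic, next to the ester-bearing carbon) has the wrong configuration and must be inverted at a centre where SN2′ attack and aromatisation compete. The two secondary hydroxyls of A2 must be told apart. The C1=C6 alkene must then take up OH and OMe trans with correct regiochemistry and facial selectivity, and the dienediol dehydrates easily to phenols. Fermentation equipment is needed.
- Comparison: the chosen strategy builds C4/C5 trans directly and forms C6–OH and C1–OMe in one bond formation without any inversion. Its price is a speculative ring closure, which alternative 1 does not need.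

Alternative 2: The C1–C2 bond is cut, giving the open-chain Z-vinylsilane dimethyl acetal A3. In the forward key step a strong Lewis acid ionises the acetal, C2 attacks the C1 oxocarbenium ion at the silicon-bearing carbon, silicon leaves, and the ring closes to A4, which is identical with 17.
- For: the acetal delivers the C1 methyl ether itself, and the ring closure ends one step before the target. On endgame economy this is stronger than the chosen strategy, whose key step is followed by five steps. Vinylsilane–acetal cyclisations are established and silicon fixes the regiochemistry.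
- Against: A3 must already carry C4, C5 and C6, both benzoates, two silyl ethers and a stereodefined trisubstituted vinylsilane, so the acyclic sequence is long. The key step makes only one stereocentre (C1), and its control rests on the conformation of an alpha-silyloxy oxocarbenium ion. The C5 benzoate can participate at the cation, and the allylic C7 benzoate and the silyl ethers are exposed to the Lewis acid.
- Comparison: the chosen strategy makes two stereocentres in the ring closure and needs only a six-step precursor with two stereocentres from one reaction. It has the longer endgame.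

Alternative 3: Two bonds are cut, C3–C4 and C1–C2, giving the dialdehyde A5 and the silyl alkyne A6. In the forward key step the alkyne complex formed from A6 with Ti(O-i-Pr)4 and i-PrMgCl adds through C3 to one aldehyde of A5 and then through C2 to the other, closing the ring to the diol A7.
- For: this is the most convergent plan, with two C–C bonds and the ring formed in one operation from two small fragments, and A5 holds C5 and C6 trans from a four-carbon chiral-pool unit. On bonds formed per step it is stronger than the chosen strategy.
- Against: A5 differs at its two ends only in the protecting groups, so which aldehyde reacts first is not controlled and two regioisomeric rings are expected. The new carbinol centres C1 and C4 have no clear control element. A7 then needs methylation of C1–OH in the presence of C4–OH (both secondary allylic), protodesilylation at C2 and exchange of protecting groups for the benzoates. The second, ring-forming aldehyde insertion has little precedent, and A5 epimerises easily.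
- Comparison: the chosen strategy has no regiochemical ambiguity (attack through C3 would give a four-membered ring), carries the methyl ether from the start and keeps C4 differentiated throughout.

Key step: step 7

Remark: the C5 oxygen is carried as a 4-methoxyphenyl ether (cleaved oxidatively like a 4-methoxybenzyl ether), because this group is built into allylboration reagent 5, whereas an allyl benzyl-type ether would undergo Wittig rearrangement on lithiation.

Remark: the enoate in 8–10 is Z (CH2OMe cis to CO2Me), the geometry that steps 3 and 4 deliver; it is erased in dienolate 11.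

## Route

Step 1
Reactants: 1 3-methoxyprop-1-yne (methyl propargyl ether)
Product: 3 4-methoxybut-2-ynal, via lithium acetylide 2 (not isolated)
Conditions: n-BuLi, THF, −78 °C; DMF, −78 → 0 °C; poured into aq. KH2PO4/MTBE, 0 °C
Reagents that add atoms: N,N-dimethylformamide, CN(C)C=O
Why: Deprotonation of the terminal alkyne and formylation of acetylide 2 with a formamide (Bouveault-type formylation); the reverse quench into phosphate buffer releases the ynal without conjugate addition of the liberated amine. No stereocentre is formed.

Step 2
Reactants: 3 4-methoxybut-2-ynal; 4 1-methoxy-4-(prop-2-en-1-yloxy)benzene (allyl 4-methoxyphenyl ether)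
Product: 6 (3S,4S)-7-methoxy-3-(4-methoxyphenoxy)hept-1-en-5-yn-4-ol, via Z-aryloxyallylborane 5 (not isolated)
Conditions: 4, s-BuLi, THF, −78 °C; (+)-Ipc2BOMe [from (−)-α-pinene]; BF3·OEt2; then 3, −78 °C; NaOH, H2O2, 0 °C → rt
Reagents that add atoms: none
Why: Brown alkoxyallylboration: lithiation of 4 gives the chelated Z-oxyallyl anion, boron transfer gives 5, and 5 adds to 3 through a closed chair transition state. The Z-geometry of 5 fixes the syn relationship of the two new centres (target C5 and C4), and the isopinocampheyl groups from (−)-α-pinene select the aldehyde face that gives the (3S,4S) isomer. C5 arrives as its aryl ether and C6 as a vinyl group.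

Step 3
Reactants: 6 (3S,4S)-7-methoxy-3-(4-methoxyphenoxy)hept-1-en-5-yn-4-ol
Product: 7 (3S,4R,5Z)-7-methoxy-3-(4-methoxyphenoxy)-5-(tributylstannyl)hepta-1,5-dien-4-ol
Conditions: Bu3SnH, [(C5Me5)RuCl]4 (cat.), CH2Cl2, rt
Reagents that add atoms: tributyltin hydride, CCCC[SnH](CCCC)CCCC
Why: Hydroxyl-directed ruthenium-catalysed trans-hydrostannation of an internal alkyne: the free propargylic hydroxyl hydrogen-bonds to the chloride ligand, so tin goes to the alkyne carbon next to the carbinol (target C3) and hydrogen to C2 from the opposite face. The terminal alkene and the aryl ether should not react. The stereocentres are untouched; the descriptor at the carbinol changes only because tin changes the priorities.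

Step 4
Reactants: 7 (3S,4R,5Z)-7-methoxy-3-(4-methoxyphenoxy)-5-(tributylstannyl)hepta-1,5-dien-4-ol
Product: 8 methyl (2Z)-2-[(1S,2S)-1-hydroxy-2-(4-methoxyphenoxy)but-3-en-1-yl]-4-methoxybut-2-enoate
Conditions: CO (1 atm), MeOH, Pd(OAc)2 (cat.), Ph3As (cat.), 1,4-benzoquinone, CF3CO2H (cat.), rt
Reagents that add atoms: carbon monoxide, [C-]#[O+]; methanol, CO
Why: Palladium-catalysed oxidative methoxycarbonylation of an alkenylstannane: tin-to-palladium transmetalation on divalent palladium, CO insertion and methanolysis give the ester with retention of alkene geometry, and benzoquinone returns zerovalent palladium to the divalent state. The neighbouring free hydroxyl assists the transmetalation. This puts C7 on C3 at the ester level.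

Step 5
Reactants: 8 methyl (2Z)-2-[(1S,2S)-1-hydroxy-2-(4-methoxyphenoxy)but-3-en-1-yl]-4-methoxybut-2-enoate
Product: 9 methyl (2Z)-2-[(1S,2S)-1-(tert-butyldimethylsilyloxy)-2-(4-methoxyphenoxy)but-3-en-1-yl]-4-methoxybut-2-enoate
Conditions: TBSOTf, 2,6-lutidine, CH2Cl2, −78 → 0 °C
Reagents that add atoms: tert-butyldimethylsilyl triflate, CC(C)(C)[Si](C)(C)OS(=O)(=O)C(F)(F)F
Why: Silylation of a hindered secondary allylic alcohol with a silyl triflate and a hindered base. The ether has to survive the aluminium reagent and amide base of step 7, the oxidant of step 9 and the hydride of step 10, and fall only to fluoride.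

Step 6
Reactants: 9 methyl (2Z)-2-[(1S,2S)-1-(tert-butyldimethylsilyloxy)-2-(4-methoxyphenoxy)but-3-en-1-yl]-4-methoxybut-2-enoate
Product: 10 methyl (2Z)-2-[(1S,2R)-1-(tert-butyldimethylsilyloxy)-2-(4-methoxyphenoxy)-3-oxopropyl]-4-methoxybut-2-enoate
Conditions: OsO4 (cat.), NaIO4, 2,6-lutidine, dioxane/H2O (3:1), rt
Reagents that add atoms: osmium tetroxide, O=[Os](=O)(=O)=O; sodium periodate, [Na+].[O-]I(=O)(=O)=O
Why: Lemieux–Johnson oxidative cleavage: OsO4 dihydroxylates the electron-rich monosubstituted alkene much faster than the trisubstituted, ester-deactivated one, and periodate cleaves the diol. 2,6-Lutidine keeps the medium near neutral so that the alpha-aryloxy aldehyde should not epimerise at C5.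

Step 7
Reactants: 10 methyl (2Z)-2-[(1S,2R)-1-(tert-butyldimethylsilyloxy)-2-(4-methoxyphenoxy)-3-oxopropyl]-4-methoxybut-2-enoate
Product: 12 methyl (3S,4R,5S,6S)-6-(tert-butyldimethylsilyloxy)-4-hydroxy-3-methoxy-5-(4-methoxyphenoxy)cyclohex-1-ene-1-carboxylate, via lithium dienolate 11 (not isolated)
Conditions: Al(OC6H3-2,6-Ph2)3 (2.2 equiv, from Me3Al and 2,6-diphenylphenol), toluene, −78 °C; lithium 2,2,6,6-tetramethylpiperidide (from the amine and n-BuLi), THF, −78 °C; aq. NH4Cl
Reagents that add atoms: none
Why: Proposed new method: the bulky aluminium phenoxide binds the aldehyde and ester carbonyls and shields the aldehyde from the amide base and from deprotonation at C5, so the lithium amide removes a C1 proton, acidified through C2=C3–C7=O, and gives dienolate 11, in which C2–C3 is a single bond and the original alkene geometry no longer matters. C1 of 11 adds to the activated C6 aldehyde, C2=C3 re-forms in conjugation with the ester, and work-up gives the C6 alcohol. The closest known reactions are the aluminium phenoxide-mediated vinylogous aldol addition of enoate dienolates to aldehydes, its macrocyclising intramolecular form and the vinylogous Mukaiyama aldol addition; closure of a cyclohexene by a dienolate bearing an alkoxy group on its nucleophilic carbon has not been shown. The ring closes in the 6-(enolendo)-exo-trig mode, and attack through C3 is excluded because it would give a four-membered ring. C1 is controlled by the enol ether geometry of 11: a methoxy group syn to C3 would point into the forming ring, so it sits anti to C3 and ends pseudo-equatorial. C6 is controlled by a chair-like transition state in which the aluminium-bound carbonyl oxygen points outward (equatorial) and the equatorial C5 aryl ether lies anti to the forming bond, so C6–OH forms trans to both neighbours and the existing C4 and C5 centres set the absolute sense. The step needs gamma-deprotonation to outrun enolisation of the aldehyde (which would epimerise C5 or expel the C4 silyloxy group), and it needs the all-equatorial chair to win over the chair with C4 and C5 axial. The first is secured by the aluminium reagent and the low temperature; the second is not secured and, should the aldolate equilibrate by retro-aldol reaction, rests on the all-trans product being the most stable isomer.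

Step 8
Reactants: 12 methyl (3S,4R,5S,6S)-6-(tert-butyldimethylsilyloxy)-4-hydroxy-3-methoxy-5-(4-methoxyphenoxy)cyclohex-1-ene-1-carboxylate
Product: 13 methyl (3S,4R,5R,6S)-4,6-bis(tert-butyldimethylsilyloxy)-3-methoxy-5-(4-methoxyphenoxy)cyclohex-1-ene-1-carboxylate
Conditions: TBSOTf, 2,6-lutidine, CH2Cl2, 0 °C
Reagents that add atoms: tert-butyldimethylsilyl triflate, CC(C)(C)[Si](C)(C)OS(=O)(=O)C(F)(F)F
Why: Silylation of the new secondary C6 hydroxyl, so that only C5 is free after step 9. No stereocentre is touched; the descriptor at C5 changes only through the priorities.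

Step 9
Reactants: 13 methyl (3S,4R,5R,6S)-4,6-bis(tert-butyldimethylsilyloxy)-3-methoxy-5-(4-methoxyphenoxy)cyclohex-1-ene-1-carboxylate
Product: 14 methyl (3S,4S,5R,6S)-4,6-bis(tert-butyldimethylsilyloxy)-5-hydroxy-3-methoxycyclohex-1-ene-1-carboxylate
Conditions: (NH4)2Ce(NO3)6, pyridine, MeCN/H2O (4:1), 0 °C
Reagents that add atoms: none
Why: Oxidative dearylation of a 4-methoxyphenyl ether: tetravalent cerium oxidises the electron-rich arene, water adds at the ipso carbon and benzoquinone is expelled, so the C5–O bond is not broken and C5 keeps its configuration. Pyridine buffers the nitric acid formed and protects the silyl ethers. The free C5 hydroxyl cannot lactonise onto C7, because C3 would become an alkene bridgehead.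

Step 10
Reactants: 14 methyl (3S,4S,5R,6S)-4,6-bis(tert-butyldimethylsilyloxy)-5-hydroxy-3-methoxycyclohex-1-ene-1-carboxylate
Product: 15 [(3S,4S,5R,6S)-4,6-bis(tert-butyldimethylsilyloxy)-5-hydroxy-3-methoxycyclohex-1-en-1-yl]methanol
Conditions: i-Bu2AlH (3.5 equiv), CH2Cl2, −78 °C; aq. potassium sodium tartrate
Reagents that add atoms: none
Why: 1,2-Reduction of the conjugated ester to the allylic alcohol with i-Bu2AlH at low temperature. The C5 hydroxyl is first converted into its aluminium alkoxide, which consumes one equivalent.

Step 11
Reactants: 15 [(3S,4S,5R,6S)-4,6-bis(tert-butyldimethylsilyloxy)-5-hydroxy-3-methoxycyclohex-1-en-1-yl]methanol; 16 benzoyl chloride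
Product: 17 [(3S,4R,5R,6S)-5-(benzoyloxy)-4,6-bis(tert-butyldimethylsilyloxy)-3-methoxycyclohex-1-en-1-yl]methyl benzoate
Conditions: 16 (3 equiv), pyridine, DMAP (cat.), CH2Cl2, 0 → 40 °C
Reagents that add atoms: benzoyl chloride (the second equivalent of 16), O=C(Cl)c1ccccc1
Why: DMAP-catalysed double acylation: one equivalent of 16 esterifies the primary allylic C7 hydroxyl and a second equivalent esterifies the secondary C5 hydroxyl, so two benzoyl groups enter the product. The C5 hydroxyl is flanked by two silyl ethers, hence the excess reagent and gentle warming; no other hydroxyl is free.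

Step 12
Reactants: 17 [(3S,4R,5R,6S)-5-(benzoyloxy)-4,6-bis(tert-butyldimethylsilyloxy)-3-methoxycyclohex-1-en-1-yl]methyl benzoate
Product: 18 [(3S,4R,5R,6S)-5-(benzoyloxy)-4,6-dihydroxy-3-methoxycyclohex-1-en-1-yl]methyl benzoate
Conditions: HF·pyridine, pyridine, THF, 0 °C → rt
Reagents that add atoms: none
Why: Fluoride-mediated cleavage of both silyl ethers under buffered, weakly acidic conditions, under which the benzoates should not migrate to the neighbouring hydroxyls and the allylic ether and ester should not ionise. This should give the target 18.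

## Compound list

1 | 3-methoxyprop-1-yne (methyl propargyl ether) | COCC#C | starting material
2 | lithium 3-methoxyprop-1-yn-1-ide (not isolated) | [Li]C#CCOC | intermediate
3 | 4-methoxybut-2-ynal | COCC#CC=O | intermediate
4 | 1-methoxy-4-(prop-2-en-1-yloxy)benzene (allyl 4-methoxyphenyl ether) | C=CCOc1ccc(OC)cc1 | starting material
5 | B-[(2Z)-3-(4-methoxyphenoxy)prop-2-en-1-yl]diisopinocampheylborane, isopinocampheyl groups from (−)-α-pinene (not isolated) | COc1ccc(O/C=C\CB([C@H]2C[C@H]3C[C@H](C3(C)C)[C@@H]2C)[C@H]2C[C@H]3C[C@H](C3(C)C)[C@@H]2C)cc1 | intermediate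
6 | (3S,4S)-7-methoxy-3-(4-methoxyphenoxy)hept-1-en-5-yn-4-ol | COCC#C[C@H](O)[C@@H](Oc1ccc(OC)cc1)C=C | intermediate
7 | (3S,4R,5Z)-7-methoxy-3-(4-methoxyphenoxy)-5-(tributylstannyl)hepta-1,5-dien-4-ol | COC/C=C(\[Sn](CCCC)(CCCC)CCCC)[C@H](O)[C@@H](Oc1ccc(OC)cc1)C=C | intermediate
8 | methyl (2Z)-2-[(1S,2S)-1-hydroxy-2-(4-methoxyphenoxy)but-3-en-1-yl]-4-methoxybut-2-enoate | COC/C=C(\C(=O)OC)[C@H](O)[C@@H](Oc1ccc(OC)cc1)C=C | intermediate
9 | methyl (2Z)-2-[(1S,2S)-1-(tert-butyldimethylsilyloxy)-2-(4-methoxyphenoxy)but-3-en-1-yl]-4-methoxybut-2-enoate | COC/C=C(\C(=O)OC)[C@H](O[Si](C)(C)C(C)(C)C)[C@@H](Oc1ccc(OC)cc1)C=C | intermediate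
10 | methyl (2Z)-2-[(1S,2R)-1-(tert-butyldimethylsilyloxy)-2-(4-methoxyphenoxy)-3-oxopropyl]-4-methoxybut-2-enoate (key-step precursor) | COC/C=C(\C(=O)OC)[C@H](O[Si](C)(C)C(C)(C)C)[C@@H](Oc1ccc(OC)cc1)C=O | intermediate
11 | lithium (3E)-2-[(1S,2R)-1-(tert-butyldimethylsilyloxy)-2-(4-methoxyphenoxy)-3-oxopropyl]-1,4-dimethoxybuta-1,3-dien-1-olate, held on the aluminium phenoxide (not isolated) | [Li+].[O-]C(OC)=C(/C=C/OC)[C@H](O[Si](C)(C)C(C)(C)C)[C@@H](Oc1ccc(OC)cc1)C=O | intermediate
12 | methyl (3S,4R,5S,6S)-6-(tert-butyldimethylsilyloxy)-4-hydroxy-3-methoxy-5-(4-methoxyphenoxy)cyclohex-1-ene-1-carboxylate (key-step product) | CO[C@H]1C=C(C(=O)OC)[C@H](O[Si](C)(C)C(C)(C)C)[C@@H](Oc2ccc(OC)cc2)[C@@H]1O | intermediate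
13 | methyl (3S,4R,5R,6S)-4,6-bis(tert-butyldimethylsilyloxy)-3-methoxy-5-(4-methoxyphenoxy)cyclohex-1-ene-1-carboxylate | CO[C@H]1C=C(C(=O)OC)[C@H](O[Si](C)(C)C(C)(C)C)[C@@H](Oc2ccc(OC)cc2)[C@@H]1O[Si](C)(C)C(C)(C)C | intermediate
14 | methyl (3S,4S,5R,6S)-4,6-bis(tert-butyldimethylsilyloxy)-5-hydroxy-3-methoxycyclohex-1-ene-1-carboxylate | CO[C@H]1C=C(C(=O)OC)[C@H](O[Si](C)(C)C(C)(C)C)[C@@H](O)[C@@H]1O[Si](C)(C)C(C)(C)C | intermediate
15 | [(3S,4S,5R,6S)-4,6-bis(tert-butyldimethylsilyloxy)-5-hydroxy-3-methoxycyclohex-1-en-1-yl]methanol | CO[C@H]1C=C(CO)[C@H](O[Si](C)(C)C(C)(C)C)[C@@H](O)[C@@H]1O[Si](C)(C)C(C)(C)C | intermediate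
16 | benzoyl chloride | O=C(Cl)c1ccccc1 | starting material
17 | [(3S,4R,5R,6S)-5-(benzoyloxy)-4,6-bis(tert-butyldimethylsilyloxy)-3-methoxycyclohex-1-en-1-yl]methyl benzoate | CO[C@H]1C=C(COC(=O)c2ccccc2)[C@H](O[Si](C)(C)C(C)(C)C)[C@@H](OC(=O)c2ccccc2)[C@@H]1O[Si](C)(C)C(C)(C)C | intermediate
18 | [(3S,4R,5R,6S)-5-(benzoyloxy)-4,6-dihydroxy-3-methoxycyclohex-1-en-1-yl]methyl benzoate | CO[C@H]1C=C(COC(=O)c2ccccc2)[C@H](O)[C@@H](OC(=O)c2ccccc2)[C@@H]1O | target

## Step count and least certain steps

Total step count: 12. Longest linear sequence: 12 steps (1 → 18); 4 and 16 are commercial.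

Step 7 (key step). The most likely failure is deprotonation of the aldehyde at C5 in place of C1, because C5–H is the most acidic C–H in 10; this would epimerise C5 or eliminate the C4 silyloxy group. Loss of the C4 silyloxy group from the dienolate itself, in which it sits beta to the enolate carbon C3, is a further elimination pathway that competes with ring closure. The second stereochemical risk is closure through the chair with C4 and C5 axial, favoured by allylic strain between the C4 substituent and the ketene acetal, which would invert C6 and C1 together. Two very bulky aluminium centres within a six-atom span may also slow the closure. The fallback forms the C1–C6 bond by allylboration and closes the ring by metathesis at C2=C3. It sets out from 10: the (Z)-γ-methoxyallyl diisopinocampheylborane made from allyl methyl ether, s-BuLi, (+)-Ipc2BOMe and BF3·OEt2 is added at −78 °C (NaBO3 work-up). Its Z-geometry and its terpene ligands set C6 and the new methoxy-bearing carbon syn and in the required absolute sense against the Felkin preference of the aldehyde, to give methyl (2Z)-2-[(1S,2S,3R,4S)-1-(tert-butyldimethylsilyloxy)-3-hydroxy-4-methoxy-2-(4-methoxyphenoxy)hex-5-en-1-yl]-4-methoxybut-2-enoate F1. Ring-closing metathesis of F1 with the second-generation Hoveyda–Grubbs catalyst in toluene at 80 °C joins the new vinyl carbon to C3, expels the old CH–CH2OMe unit as a volatile alkene, and comes back to the route at 12.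

Step 3. Tin may be delivered to C2 in place of C3, because both propargylic carbons carry oxygen and only the hydrogen bond of the free hydroxyl distinguishes them; the 1,5-enyne could also cycloisomerise on ruthenium. The fallback avoids alkyne hydrometalation by starting from a haloenal. It sets out from 4 through borane 5. (2Z)-2-Bromo-4-methoxybut-2-enal F2, from the Wittig reaction of methoxyacetaldehyde with Ph3P=C(Br)CHO, is treated with 5 under the conditions of step 2 to give (3S,4R,5Z)-5-bromo-7-methoxy-3-(4-methoxyphenoxy)hepta-1,5-dien-4-ol F3. Silylation (TBSOTf, 2,6-lutidine) gives {[(3S,4R,5Z)-5-bromo-7-methoxy-3-(4-methoxyphenoxy)hepta-1,5-dien-4-yl]oxy}(tert-butyl)dimethylsilane F4. Methoxycarbonylation of the alkenyl bromide (Pd(PPh3)4, CO, Et3N, MeOH/DMF, 60 °C) comes back to the route at 9.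

Step 4. Protodestannylation or homocoupling of the stannane may outrun carbonylation, and the acylpalladium intermediate may be trapped by the neighbouring hydroxyl or the vinyl group. The fallback changes the electrophile class. It sets out from 7: iododestannylation (I2, CH2Cl2, 0 °C) with retention gives (3S,4R,5Z)-5-iodo-7-methoxy-3-(4-methoxyphenoxy)hepta-1,5-dien-4-ol F5. Silylation gives tert-butyl{[(3S,4R,5Z)-5-iodo-7-methoxy-3-(4-methoxyphenoxy)hepta-1,5-dien-4-yl]oxy}dimethylsilane F6. Alkoxycarbonylation on zerovalent palladium (Pd(PPh3)4, CO, Et3N, MeOH, 50 °C) comes back to the route at 9.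

Step 2. Enantio- or diastereoselectivity may erode, because the ynal is a small, linear aldehyde, the Z-allyl boron reagent can isomerise above −78 °C, and ortho-lithiation of 4 competes with allylic lithiation. The fallback sets the same two centres by an auxiliary-controlled syn-glycolate aldol. It sets out from 3: the dibutylboron enolate (Bu2BOTf, i-Pr2NEt, CH2Cl2, −78 → 0 °C) of (4R)-4-benzyl-3-[(4-methoxyphenoxy)acetyl]-1,3-oxazolidin-2-one F7 adds to 3 to give the Evans syn adduct (4R)-4-benzyl-3-[(2R,3S)-3-hydroxy-6-methoxy-2-(4-methoxyphenoxy)hex-4-ynoyl]-1,3-oxazolidin-2-one F8. Transamidation (Me3Al, MeONHMe·HCl) gives (2R,3S)-3-hydroxy-N,6-dimethoxy-2-(4-methoxyphenoxy)-N-methylhex-4-ynamide F9. Reduction with i-Bu2AlH at −78 °C gives (2R,3S)-3-hydroxy-6-methoxy-2-(4-methoxyphenoxy)hex-4-ynal F10. Non-basic Takai–Lombardo methylenation (Zn, CH2Br2, TiCl4) comes back to the route at 6.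

## Further compounds

F1 | step 7 | methyl (2Z)-2-[(1S,2S,3R,4S)-1-(tert-butyldimethylsilyloxy)-3-hydroxy-4-methoxy-2-(4-methoxyphenoxy)hex-5-en-1-yl]-4-methoxybut-2-enoate | COC/C=C(\C(=O)OC)[C@H](O[Si](C)(C)C(C)(C)C)[C@@H](Oc1ccc(OC)cc1)[C@H](O)[C@@H](OC)C=C
F2 | step 3 | (2Z)-2-bromo-4-methoxybut-2-enal | COC/C=C(\Br)C=O
F3 | step 3 | (3S,4R,5Z)-5-bromo-7-methoxy-3-(4-methoxyphenoxy)hepta-1,5-dien-4-ol | COC/C=C(\Br)[C@H](O)[C@@H](Oc1ccc(OC)cc1)C=C
F4 | step 3 | {[(3S,4R,5Z)-5-bromo-7-methoxy-3-(4-methoxyphenoxy)hepta-1,5-dien-4-yl]oxy}(tert-butyl)dimethylsilane | COC/C=C(\Br)[C@H](O[Si](C)(C)C(C)(C)C)[C@@H](Oc1ccc(OC)cc1)C=C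
F5 | step 4 | (3S,4R,5Z)-5-iodo-7-methoxy-3-(4-methoxyphenoxy)hepta-1,5-dien-4-ol | COC/C=C(\I)[C@H](O)[C@@H](Oc1ccc(OC)cc1)C=C
F6 | step 4 | tert-butyl{[(3S,4R,5Z)-5-iodo-7-methoxy-3-(4-methoxyphenoxy)hepta-1,5-dien-4-yl]oxy}dimethylsilane | COC/C=C(\I)[C@H](O[Si](C)(C)C(C)(C)C)[C@@H](Oc1ccc(OC)cc1)C=C
F7 | step 2 | (4R)-4-benzyl-3-[(4-methoxyphenoxy)acetyl]-1,3-oxazolidin-2-one | COc1ccc(OCC(=O)N2[C@H](Cc3ccccc3)COC2=O)cc1
F8 | step 2 | (4R)-4-benzyl-3-[(2R,3S)-3-hydroxy-6-methoxy-2-(4-methoxyphenoxy)hex-4-ynoyl]-1,3-oxazolidin-2-one | COCC#C[C@H](O)[C@@H](Oc1ccc(OC)cc1)C(=O)N1[C@H](Cc2ccccc2)COC1=O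
F9 | step 2 | (2R,3S)-3-hydroxy-N,6-dimethoxy-2-(4-methoxyphenoxy)-N-methylhex-4-ynamide | COCC#C[C@H](O)[C@@H](Oc1ccc(OC)cc1)C(=O)N(C)OC
F10 | step 2 | (2R,3S)-3-hydroxy-6-methoxy-2-(4-methoxyphenoxy)hex-4-ynal | COCC#C[C@H](O)[C@@H](Oc1ccc(OC)cc1)C=O
A1 | alternative 1 | ethyl benzoate | CCOC(=O)c1ccccc1
A2 | alternative 1 | ethyl (5S,6R)-5,6-dihydroxycyclohexa-1,3-diene-1-carboxylate | CCOC(=O)C1=CC=C[C@H](O)[C@@H]1O
A3 | alternative 2 | (2Z,3S,4R,5S)-4-(benzoyloxy)-3,5-bis(tert-butyldimethylsilyloxy)-6,6-dimethoxy-2-[(trimethylsilyl)methylidene]hexyl benzoate | COC(OC)[C@@H](O[Si](C)(C)C(C)(C)C)[C@H](OC(=O)c1ccccc1)[C@@H](O[Si](C)(C)C(C)(C)C)/C(COC(=O)c1ccccc1)=C\[Si](C)(C)C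
A4 | alternative 2 | [(3S,4R,5R,6S)-5-(benzoyloxy)-4,6-bis(tert-butyldimethylsilyloxy)-3-methoxycyclohex-1-en-1-yl]methyl benzoate (identical with 17) | CO[C@H]1C=C(COC(=O)c2ccccc2)[C@H](O[Si](C)(C)C(C)(C)C)[C@@H](OC(=O)c2ccccc2)[C@@H]1O[Si](C)(C)C(C)(C)C
A5 | alternative 3 | (2S,3S)-2-(tert-butyldimethylsilyloxy)-3-(4-methoxybenzyloxy)butanedial | O=C[C@@H](OCc1ccc(OC)cc1)[C@H](O[Si](C)(C)C(C)(C)C)C=O
A6 | alternative 3 | tert-butyldimethyl{[3-(trimethylsilyl)prop-2-yn-1-yl]oxy}silane | C[Si](C)(C)C#CCO[Si](C)(C)C(C)(C)C
A7 | alternative 3 | 5-(4-methoxybenzyloxy)-6-(tert-butyldimethylsilyloxy)-3-[(tert-butyldimethylsilyloxy)methyl]-2-(trimethylsilyl)cyclohex-2-ene-1,4-diol | O[C@H]1C([Si](C)(C)C)=C(CO[Si](C)(C)C(C)(C)C)[C@H](O)[C@@H](OCc2ccc(OC)cc2)[C@@H]1O[Si](C)(C)C(C)(C)C
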